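The readings come from a simulation for an exercise; the scatter is artificial.

Count this reaction in turnovers, the number of target molecules one enzyme makes before it stops, because an enzyme may wear out by cycles as well as by the clock.

| flask | starting material | second substrate | free enzyme | temperature | remark | time |
|---|---|---|---|---|---|---|
| Friday's | 0.094 M | 1.5 equiv | 0.032 mol% | 15 °C | run made earlier |  |
| Monday's | 0.21 M | 1.5 equiv | 0.032 mol% | 28 °C | run made earlier |  |
| Sunday's | 0.14 M | 3 equiv | 0.032 mol% | 15 °C | run made earlier |  |
| north-east | 0.14 M | 1.50 equiv | 0.032 mol% | 35 °C |  | 8.0 min |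
| north-west | 0.14 M | 1.50 equiv | 0.032 mol% | 20 °C |  | 8.0 min |

| run | time / min | target / % | starting material / % |
|---|---|---|---|
| Friday's | 2.00 | 85.6 | 14.2 |
| Friday's | 2.50 | 94.7 | 4.3 |
| Friday's | 5.00 | 99.2 | 0 |
| Friday's | 8.00 | 99.2 | 0 |
| Friday's | 15.0 | 99.8 | 0 |
| Friday's | 20.0 | 100.2 | 0 |
| Monday's | 1.33 | 83.6 | 16.4 |
| Monday's | 2.50 | 92.1 | 8.7 |
| Monday's | 4.00 | 92.6 | 7.2 |
| Monday's | 5.00 | 92.4 | 7.9 |
| Monday's | 6.00 | 93.7 | 6.7 |
| Monday's | 8.00 | 92.0 | 7.1 |
| Sunday's | 2.00 | 100.1 | 0.4 |
| Sunday's | 4.00 | 98.9 | 0.8 |
| Sunday's | 6.00 | 99.4 | 0 |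
| Sunday's | 10.0 | 100.3 | 0.2 |
| Sunday's | 20.0 | 99.4 | 0 |

(scatter of a reading: 0.5 percentage points)



* the best flask by amount of target, in percent of the starting material charged; "all alike" if 1.5 percentage points covers them all (north-east / north-west / all alike)
* amount of target at the end, in percent of the starting material charged, north-east
* amount of target at the end, in percent of the starting material charged, north-west

At 0.032 mol%, a complete flask needs 3120 turnovers per enzyme. Friday's and Monday's flasks share their equivalents and loading, but they differ in two settings: Monday's is more concentrated, 0.21 M against 0.094 M, and hotter, 28 °C against 15 °C. Friday's reaches 100.2%, and its enzyme delivered what was needed. Monday's, at 28 °C, stands still from 4.00 min to 8.00 min at about 92.7%, with 7.1% of starting material still there. That reads as stopped enzyme, not spent reagent, and gives 2900 turnovers.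

Sunday's flask, richer in second substrate, stands at 100.1% after 2.00 min, where Friday's stands at 85.6%. So my own reckoning takes second substrate as the concentration that sets the pace, pseudo-first-order in it, and lets turnovers grow in proportion to it. Dividing Monday's turnovers by its average second substrate gives the turnover allowance, turnovers per unit concentration of second substrate: 13300 L mol⁻¹.

At Monday's temperature, the 0.14 M charge then reaches 68.9%. North-east is hotter, so I put it below that figure. North-west, at 20 °C, I put near complete.

The forecast, holding that “the enzyme is probably dying”, names north-west as best, with 55% for north-east and 99% for north-west. The flasks give 32.4% in north-east and >99.9% in north-west, so north-west is best.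

    free enzyme → unfolded enzyme (k = 0.00150 s⁻¹, Ea = 264 kJ mol⁻¹)
    starting material + free enzyme ⇌ starting complex (K = 340 L mol⁻¹, k = 32000 L mol⁻¹ s⁻¹, Ea = 20.0 kJ mol⁻¹, ΔH = −40.0 kJ mol⁻¹)
    second substrate + starting complex ⇌ ternary complex (K = 5.30 L mol⁻¹, k = 4800 L mol⁻¹ s⁻¹, Ea = 39.0 kJ mol⁻¹, ΔH = −59.0 kJ mol⁻¹)
    ternary complex → free enzyme + target (k = 110 s⁻¹, Ea = 54.0 kJ mol⁻¹)
    starting complex → spent catalyst (k = 0.0130 s⁻¹, Ea = 85.0 kJ mol⁻¹)
    (constants at 20 °C)

North-east's result puts the allowance at 5400 L mol⁻¹, down from Monday's 13300 L mol⁻¹. North-east holds its 32.4% of target by 4.00 min and ends with 76.7% of its catalyst as spent catalyst. The main reason for the shortfall is the way back from ternary complex to second substrate and starting complex: without it, north-east gives 99.0%. The neighbour with 0.900 equiv of second substrate, put at 19.4% by that allowance, ends at 20.1%.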